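## Analysis of the target

The target is the 7-O-prenyl ether of (2R,3R)-dihydroquercetin. It is a chroman-4-one (rings A and C) with a catechol (ring B) on C2, a hydroxyl on C3, a hydrogen-bonded hydroxyl on C5 and the prenyloxy group on C7. C2 and C3 are the only stereocentres; they are adjacent, both R and trans, so aryl and hydroxyl sit diequatorial on ring C, which is also the thermodynamically preferred arrangement. Both centres are labile: C3 is alpha to the C4 ketone, and the O1–C2 bond is a benzylic ether beta to that ketone. That bond opens by retro-oxa-Michael reaction in base and can ionise in strong acid with help from the 4'-oxygen. The catechol is easily oxidised, the prenyl ether is acid-labile and would be reduced under hydrogenation, and the flavanonol as a whole dehydrogenates readily to the flavonol. The difficulty therefore lies in the order of events: five oxygens must be told apart so that only O7 is alkylated, the absolute configuration must be set in an open-chain precursor, and everything after ring closure must run near neutrality. The feature on which the plan rests is C4a of ring A. It lies between C5–O and C8a–O1 and para to C7–O, the position at which a 1,3,5-trioxygenated benzene reacts with electrophiles. As long as O5 and O7 carry the same group, the two carbons ortho to O1 in an open aryl ether are equivalent, so closing C4–C4a by acylation from a chain hanging on O1 can give only one chromanone.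

## Retrosynthetic reasoning

**23 ⇒ 22.** The last operation is removal of the two catechol silyl ethers. Silicon is used on ring B because a buffered fluoride source removes it without touching the prenyl ether, the ketone or the two stereocentres. An acid-labile or base-labile group at this point would endanger the prenyl ether or ring C.

**22 ⇒ 20 + 21.** The O7–prenyl bond is cut next. The prenyl alkene cannot pass through a hydrogenolysis, so it must be introduced after the benzyl groups have gone. In 20 the three free hydroxyls differ strongly: 7-OH is para to the carbonyl and the most acidic, 5-OH is locked in a hydrogen bond to C4=O, and 3-OH is an ordinary hindered secondary alcohol. A Mitsunobu reaction with 21 exploits this difference without any base.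

**20 ⇒ 19.** The three benzyl ethers (O3, O5, O7) are removed together by hydrogenolysis, to which the aryl silyl ethers are inert. Identical benzyl groups on O5 and O7 are what make ring A symmetric in the key step.

**19 ⇒ 17 (through 18).** This is the strategic cut, C4–C4a. Ring C is opened to the 3-aryloxypropanoic acid 17, in which C2, C3 and all oxygens are already in place. The forward reaction is an intramolecular Friedel–Crafts acylation through the mixed anhydride 18. The bond is cut here because the chain is tethered through O1 and can only reach the two equivalent ortho carbons. The stereochemical problem is thereby moved into acyclic chemistry, and the ring closure has no regiochemical choice to make.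

**17 ⇒ 15 (through 16) ⇒ 14.** The carboxyl group is carried as a silyl-protected primary alcohol until the aryl ether exists. With a carbonyl beta to the carbinol, ether formation would compete with elimination and retro-aldol cleavage; at the alcohol oxidation level neither is possible. Mild acid removes the alkyl silyl ether of 14 without touching the aryl silyl ethers, and a halogen-free oxidation takes 15 through aldehyde 16 to 17.

**14 ⇒ 12 + 13.** The O1–C2 bond is formed by Mitsunobu etherification of the benzylic alcohol 12 with the symmetric phenol 13, with inversion. The alternative is arylation of an alkoxide with retention, which needs hot base. That is unsuitable for aryl silyl ethers and would also demand the less general anti glycolate aldol. Using inversion means the required precursor is the syn aldol, the most dependable glycolate aldol there is.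

**12 ⇒ 10 ⇒ 9.** The primary silyl ether of 12 comes from selective silylation of diol 10 with 11. Diol 10 comes from reductive removal of the auxiliary from aldol adduct 9, which returns 4.

**9 ⇒ 3 + 7 (through 8).** The C2–C3 bond (flavonoid numbering) is made by the syn-selective boron aldol of glycolate imide 7, via its Z enolate 8, with the ring B aldehyde 3. This step sets both stereocentres: the benzyloxy-bearing carbon in its final configuration and the carbinol as the epimer that step 6 inverts. Aldehyde 3 comes from 1 and 2; imide 7 comes from 4 and 5 through 6.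

## Alternatives that were turned down

**Alternative 1:** Ring C is made first and alone, by cutting C2–C3 and O1–C8a. The forward step is a hetero-Diels–Alder reaction (concerted or as aldol addition then cyclisation) between ring B aldehyde A3 and oxygenated diene A2 under a chiral Lewis acid, followed by elimination of the methoxy group to give dihydropyranone A1.
- For it: both stereocentres are set catalytically in one step from achiral partners. On stereochemical economy this is stronger than the chosen route, which uses a stoichiometric auxiliary and an inversion.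
- Against it: the extra siloxy group on the diene terminus makes the 2,3-relative configuration depend on diene geometry and on the mechanism, so trans is not assured. More seriously, A1 contains nothing of ring A. Four carbons and two differentiated oxygens would have to be annulated onto the C4a=C8a double bond of a beta-alkoxy enone, which is a poor dienophile and a poor acceptor, and then aromatised while C3 sits beside a ketone.
- Comparison: the chosen route takes ring A ready-made as 13 and needs one ring closure without regiochemical ambiguity; this alternative's steps pile up after its key step.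

**Alternative 2:** Both O1–C8a and C4–C4a are cut, so ring A arrives as an aryne from silyl triflate A5 and the chain as hydroxy ester A6. In the forward step fluoride generates the aryne, the alkoxide of A6 adds at the carbon remote from the C5 oxygen (the inductive effect of that oxygen places the aryl anion at C4a), and the anion closes onto the ester to give A4.
- For it: this is the most convergent plan. It forms two bonds and ring C in one step, the regiochemistry is electronically reasonable, and the prenyl group is already in place, so no late selective alkylation is needed. On convergence and bond count it is stronger than the chosen route.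
- Against it: the nucleophile is an aldol alkoxide under basic conditions, so retro-aldol cleavage and epimerisation alpha to the ester are open pathways. The aryl anion can be protonated instead of cyclising, giving only the open ether. Four methoxymethyl groups must finally be removed with acid in the presence of the acid-labile prenyl aryl ether. A5 needs several steps to place three different oxygen substituents and a C-silyl group on one benzene ring.
- Comparison: the chosen route is longer and linear, but it separates ether formation (neutral, stereospecific) from acylation and ends with fluoride, not acid.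

**Alternative 3:** Ring A is dismantled completely (C4a–C5, C5–C6, C7–C8), leaving chiral diazoketone A8 and siloxyalkyne A9. In the forward step irradiation causes Wolff rearrangement to a vinylketene, which adds A9 to give a 4-vinylcyclobutenone. Thermal 4-pi opening, 6-pi electrocyclisation and tautomerisation then give A7.
- For it: O5 (free) and O7 (silylated) are differentiated by construction. That is stronger than the chosen route, which relies on an acidity difference in step 11. Three carbon–carbon bonds form in one operation.
- Against it: A8 presupposes the chiral pyranone of a plan like alternative 1, plus C-acylation at C8a and diazo transfer, so the precursor is long. The diazoketone also contains a beta-alkoxy enone chromophore that can compete under irradiation. Two stereocentres flanking a ketone must survive light and heat, and the acid-labile protecting groups again clash with the prenyl ether.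
- Comparison: the chosen route buys ring A and reaches its precursor by eight conventional steps; the benzannulation builds what can be bought.

Key step: step 9

Assumption: 3,5-bis(benzyloxy)phenol (13), (R)-4-benzyloxazolidin-2-one (4) and benzyloxyacetyl chloride (5) are treated as catalogue compounds.

## Route

Step 1
Reactants: 1 3,4-dihydroxybenzaldehyde; 2 chlorotriisopropylsilane
Product: 3 3,4-bis(triisopropylsilyloxy)benzaldehyde
Conditions: TIPSCl (2.5 equiv), imidazole, DMAP (cat.), DMF, rt → 40 °C
Reagents that add atoms: chlorotriisopropylsilane (2), CC(C)[Si](Cl)(C(C)C)C(C)C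
Why: Imidazole-promoted O-silylation of both phenols; excess chloride and gentle warming should bring the second, more hindered silyl group onto the catechol. These ethers resist hydrogenolysis, mild acid and Mitsunobu conditions and leave with fluoride at the end.

Step 2
Reactants: 4 (R)-4-benzyloxazolidin-2-one; 5 benzyloxyacetyl chloride
Product: 7 (R)-4-benzyl-3-[2-(benzyloxy)acetyl]oxazolidin-2-one, via N-lithiated oxazolidinone 6 (not isolated)
Conditions: n-BuLi, THF, −78 °C; then 5, −78 → 0 °C
Reagents that add atoms: benzyloxyacetyl chloride (5), O=C(Cl)COCc1ccccc1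
Why: N-acylation of the lithiated oxazolidinone with an acid chloride, the standard preparation of N-acyl oxazolidinones; at −78 °C the lithium amide is acylated faster than the acid chloride can form a ketene.

Step 3
Reactants: 7 (R)-4-benzyl-3-[2-(benzyloxy)acetyl]oxazolidin-2-one; 3 3,4-bis(triisopropylsilyloxy)benzaldehyde
Product: 9 (R)-4-benzyl-3-[(2R,3S)-2-(benzyloxy)-3-hydroxy-3-[3,4-bis(triisopropylsilyloxy)phenyl]propanoyl]oxazolidin-2-one, via dibutylboron Z-enolate 8 (not isolated)
Conditions: Bu2BOTf, Et3N, CH2Cl2, 0 °C; then 3, −78 → 0 °C; pH 7 buffer, MeOH, H2O2, 0 °C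
Reagents that add atoms: none
Why: Evans syn aldol reaction: soft enolisation gives the Z boron enolate 8, which reacts through a closed chair (Zimmerman–Traxler) transition state with the auxiliary carbonyl turned away from the enolate oxygen, so the aldehyde adds to the face remote from the benzyl group with its aryl group equatorial. The benzyloxy carbon (later C3 of the flavanonol) is thereby set as R in its final form, and the carbinol carbon (later C2) is set as S, the epimer that step 6 inverts.

Step 4
Reactants: 9 (R)-4-benzyl-3-[(2R,3S)-2-(benzyloxy)-3-hydroxy-3-[3,4-bis(triisopropylsilyloxy)phenyl]propanoyl]oxazolidin-2-one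
Product: 10 (1S,2S)-2-(benzyloxy)-1-[3,4-bis(triisopropylsilyloxy)phenyl]propane-1,3-diol
Conditions: LiBH4, MeOH (1 equiv), THF, 0 °C
Reagents that add atoms: none
Why: Reductive cleavage of the N-acyl oxazolidinone: LiBH4 attacks the activated exocyclic carbonyl and reduces it to the primary alcohol, releasing the auxiliary for recovery. Silyl and benzyl ethers are inert, and the medium is not basic enough for retro-aldol cleavage.

Step 5
Reactants: 10 (1S,2S)-2-(benzyloxy)-1-[3,4-bis(triisopropylsilyloxy)phenyl]propane-1,3-diol; 11 tert-butylchlorodimethylsilane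
Product: 12 (1S,2S)-2-(benzyloxy)-3-[(tert-butyldimethylsilyl)oxy]-1-[3,4-bis(triisopropylsilyloxy)phenyl]propan-1-ol
Conditions: TBSCl (1.05 equiv), imidazole, CH2Cl2, 0 °C
Reagents that add atoms: tert-butylchlorodimethylsilane (11), CC(C)(C)[Si](C)(C)Cl
Why: Selective silylation: the unhindered primary hydroxyl reacts far faster than the secondary benzylic one flanked by a branched carbon, so one equivalent of chloride should mask only the future carboxyl carbon.

Step 6
Reactants: 12 (1S,2S)-2-(benzyloxy)-3-[(tert-butyldimethylsilyl)oxy]-1-[3,4-bis(triisopropylsilyloxy)phenyl]propan-1-ol; 13 3,5-bis(benzyloxy)phenol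
Product: 14 [(2S,3R)-2-(benzyloxy)-3-[3,5-bis(benzyloxy)phenoxy]-3-[3,4-bis(triisopropylsilyloxy)phenyl]propoxy](tert-butyl)dimethylsilane
Conditions: PPh3, DIAD, toluene, 0 °C → rt
Reagents that add atoms: 3,5-bis(benzyloxy)phenol (13), Oc1cc(OCc2ccccc2)cc(OCc2ccccc2)c1
Why: Mitsunobu etherification: the phosphonium-activated benzylic carbinol is displaced by the phenoxide of 13 in an SN2 process with inversion, which turns the syn aldol pattern into the required anti one and sets the future C2 as R. The non-polar solvent and low temperature keep the ion pair tight and disfavour ionisation, and with no carbonyl beta to the carbinol there is no easy elimination path.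

Step 7
Reactants: 14 [(2S,3R)-2-(benzyloxy)-3-[3,5-bis(benzyloxy)phenoxy]-3-[3,4-bis(triisopropylsilyloxy)phenyl]propoxy](tert-butyl)dimethylsilane
Product: 15 (2S,3R)-2-(benzyloxy)-3-[3,5-bis(benzyloxy)phenoxy]-3-[3,4-bis(triisopropylsilyloxy)phenyl]propan-1-ol
Conditions: CSA (cat.), MeOH/CH2Cl2, 0 °C
Reagents that add atoms: none
Why: Acid-catalysed methanolysis of the primary alkyl silyl ether; aryl triisopropylsilyl ethers are labile to base and fluoride but not to mild acid, and the benzyl and aryl ethers are untouched at this acidity.

Step 8
Reactants: 15 (2S,3R)-2-(benzyloxy)-3-[3,5-bis(benzyloxy)phenoxy]-3-[3,4-bis(triisopropylsilyloxy)phenyl]propan-1-ol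
Product: 17 (2R,3R)-2-(benzyloxy)-3-[3,5-bis(benzyloxy)phenoxy]-3-[3,4-bis(triisopropylsilyloxy)phenyl]propanoic acid, via aldehyde 16 (not isolated)
Conditions: TEMPO (cat.), PhI(OAc)2, CH2Cl2/MeCN/H2O, rt
Reagents that add atoms: water, O
Why: Oxoammonium-mediated oxidation of the primary alcohol to aldehyde 16, whose hydrate is oxidised on to the acid in the same flask. No chlorine-based oxidant is present, so the electron-rich ring A should not be halogenated, and the near-neutral medium should not epimerise the alpha-alkoxy aldehyde; the descriptor at the benzyloxy carbon changes from S to R only because the priorities change.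

Step 9
Reactants: 17 (2R,3R)-2-(benzyloxy)-3-[3,5-bis(benzyloxy)phenoxy]-3-[3,4-bis(triisopropylsilyloxy)phenyl]propanoic acid
Product: 19 (2R,3R)-3,5,7-tris(benzyloxy)-2-[3,4-bis(triisopropylsilyloxy)phenyl]chroman-4-one, via mixed trifluoroacetic anhydride 18 (not isolated)
Conditions: (CF3CO)2O (1.5 equiv), CH2Cl2, 0 °C → rt
Reagents that add atoms: none
Why: Trifluoroacetic anhydride converts 17 into mixed anhydride 18; the ring A carbon ortho to O1, activated by O1 and one benzyloxy group in ortho positions and by the other benzyloxy group in the para position, attacks the non-fluorinated acyl carbon, and loss of trifluoroacetate and rearomatisation of the Wheland intermediate give the aryl ketone, forming C4–C4a and ring C. The closest known reaction type is the intramolecular Friedel–Crafts acylation of 3-aryloxypropanoic acids to chroman-4-ones under anhydride activation. Ring C closes in a 6-exo-trig mode at the acyl carbon, the carbonyl being exocyclic to the new ring. No stereocentre is created: C2 and C3 are carried through, and because the trans-diequatorial product is also the thermodynamic one, reversible enolisation at C3 cannot erode it. Regioselectivity is secured by the substrate, since the tether reaches only the two carbons ortho to O1 and these are interchanged by rotation about the O1–aryl bond as long as O5 and O7 both carry benzyl. Chemoselectivity over ring B (which could only close a five-membered indanone and has a single para oxygen) and over the benzyl rings follows from the much higher nucleophilicity of the trioxygenated ring A. Direct attack on the mixed anhydride avoids a free alpha-alkoxy acylium ion that could lose CO, and the absence of base excludes ketene formation at C3.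

Step 10
Reactants: 19 (2R,3R)-3,5,7-tris(benzyloxy)-2-[3,4-bis(triisopropylsilyloxy)phenyl]chroman-4-one
Product: 20 (2R,3R)-3,5,7-trihydroxy-2-[3,4-bis(triisopropylsilyloxy)phenyl]chroman-4-one
Conditions: H2 (1 atm), Pd(OH)2 on carbon, EtOAc/THF, rt
Reagents that add atoms: none
Why: Catalytic hydrogenolysis of the two aryl benzyl ethers and the aliphatic one; the silyl ethers are inert. The ketone (deactivated by the donor oxygens and then by the 5-OH hydrogen bond) and the ring C–O1 bond should react more slowly, so the reaction is stopped after uptake of three equivalents.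

Step 11
Reactants: 20 (2R,3R)-3,5,7-trihydroxy-2-[3,4-bis(triisopropylsilyloxy)phenyl]chroman-4-one; 21 3-methylbut-2-en-1-ol
Product: 22 (2R,3R)-3,5-dihydroxy-7-[(3-methylbut-2-en-1-yl)oxy]-2-[3,4-bis(triisopropylsilyloxy)phenyl]chroman-4-one
Conditions: PPh3, DIAD, 21 (1.1 equiv), THF, 0 °C → rt
Reagents that add atoms: 3-methylbut-2-en-1-ol (21), CC(C)=CCO
Why: Mitsunobu alkylation of a phenol by a primary allylic alcohol: 7-OH, para to the carbonyl, is the most acidic site and acts as the pronucleophile, 5-OH is held in the hydrogen bond to C4=O, and 3-OH is not acidic enough. The primary alcohol 21 is activated much faster than the hindered secondary 3-OH, and SN2 attack at its primary carbon gives the linear prenyl ether.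

Step 12
Reactants: 22 (2R,3R)-3,5-dihydroxy-7-[(3-methylbut-2-en-1-yl)oxy]-2-[3,4-bis(triisopropylsilyloxy)phenyl]chroman-4-one
Product: 23 (2R,3R)-2-(3,4-dihydroxyphenyl)-3,5-dihydroxy-7-[(3-methylbut-2-en-1-yl)oxy]chroman-4-one
Conditions: Bu4NF, AcOH, THF, 0 °C
Reagents that add atoms: none
Why: Fluoride-induced cleavage of the two aryl silyl ethers, which leave as phenoxides; acetic acid buffering keeps the medium from turning basic, so ring C should not open and the catechol should not be oxidised, and the prenyl ether is inert to fluoride.

## Compound list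

1 | 3,4-dihydroxybenzaldehyde | O=Cc1ccc(O)c(O)c1 | starting material
2 | chlorotriisopropylsilane | CC(C)[Si](Cl)(C(C)C)C(C)C | starting material
3 | 3,4-bis(triisopropylsilyloxy)benzaldehyde | O=Cc1ccc(O[Si](C(C)C)(C(C)C)C(C)C)c(O[Si](C(C)C)(C(C)C)C(C)C)c1 | intermediate
4 | (R)-4-benzyloxazolidin-2-one | O=C1N[C@H](Cc2ccccc2)CO1 | starting material
5 | benzyloxyacetyl chloride | O=C(Cl)COCc1ccccc1 | starting material
6 | lithium salt of (R)-4-benzyloxazolidin-2-one (N-lithiated) | [Li]N1[C@H](Cc2ccccc2)COC1=O | intermediate
7 | (R)-4-benzyl-3-[2-(benzyloxy)acetyl]oxazolidin-2-one | O=C(COCc1ccccc1)N1[C@H](Cc2ccccc2)COC1=O | intermediate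
8 | dibutylboron Z-enolate of 7 | CCCCB(CCCC)O/C(=C\OCc1ccccc1)N1[C@H](Cc2ccccc2)COC1=O | intermediate
9 | (R)-4-benzyl-3-[(2R,3S)-2-(benzyloxy)-3-hydroxy-3-[3,4-bis(triisopropylsilyloxy)phenyl]propanoyl]oxazolidin-2-one | O[C@@H](c1ccc(O[Si](C(C)C)(C(C)C)C(C)C)c(O[Si](C(C)C)(C(C)C)C(C)C)c1)[C@@H](OCc1ccccc1)C(=O)N1[C@H](Cc2ccccc2)COC1=O | intermediate
10 | (1S,2S)-2-(benzyloxy)-1-[3,4-bis(triisopropylsilyloxy)phenyl]propane-1,3-diol | O[C@@H](c1ccc(O[Si](C(C)C)(C(C)C)C(C)C)c(O[Si](C(C)C)(C(C)C)C(C)C)c1)[C@@H](OCc1ccccc1)CO | intermediate
11 | tert-butylchlorodimethylsilane | CC(C)(C)[Si](C)(C)Cl | starting material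
12 | (1S,2S)-2-(benzyloxy)-3-[(tert-butyldimethylsilyl)oxy]-1-[3,4-bis(triisopropylsilyloxy)phenyl]propan-1-ol | O[C@@H](c1ccc(O[Si](C(C)C)(C(C)C)C(C)C)c(O[Si](C(C)C)(C(C)C)C(C)C)c1)[C@@H](OCc1ccccc1)CO[Si](C)(C)C(C)(C)C | intermediate
13 | 3,5-bis(benzyloxy)phenol | Oc1cc(OCc2ccccc2)cc(OCc2ccccc2)c1 | starting material
14 | [(2S,3R)-2-(benzyloxy)-3-[3,5-bis(benzyloxy)phenoxy]-3-[3,4-bis(triisopropylsilyloxy)phenyl]propoxy](tert-butyl)dimethylsilane | c1ccccc1COc1cc(OCc2ccccc2)cc(c1)O[C@H](c1ccc(O[Si](C(C)C)(C(C)C)C(C)C)c(O[Si](C(C)C)(C(C)C)C(C)C)c1)[C@@H](OCc1ccccc1)CO[Si](C)(C)C(C)(C)C | intermediate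
15 | (2S,3R)-2-(benzyloxy)-3-[3,5-bis(benzyloxy)phenoxy]-3-[3,4-bis(triisopropylsilyloxy)phenyl]propan-1-ol | c1ccccc1COc1cc(OCc2ccccc2)cc(c1)O[C@H](c1ccc(O[Si](C(C)C)(C(C)C)C(C)C)c(O[Si](C(C)C)(C(C)C)C(C)C)c1)[C@@H](OCc1ccccc1)CO | intermediate
16 | (2R,3R)-2-(benzyloxy)-3-[3,5-bis(benzyloxy)phenoxy]-3-[3,4-bis(triisopropylsilyloxy)phenyl]propanal | c1ccccc1COc1cc(OCc2ccccc2)cc(c1)O[C@H](c1ccc(O[Si](C(C)C)(C(C)C)C(C)C)c(O[Si](C(C)C)(C(C)C)C(C)C)c1)[C@@H](OCc1ccccc1)C=O | intermediate
17 | (2R,3R)-2-(benzyloxy)-3-[3,5-bis(benzyloxy)phenoxy]-3-[3,4-bis(triisopropylsilyloxy)phenyl]propanoic acid | c1ccccc1COc1cc(OCc2ccccc2)cc(c1)O[C@H](c1ccc(O[Si](C(C)C)(C(C)C)C(C)C)c(O[Si](C(C)C)(C(C)C)C(C)C)c1)[C@@H](OCc1ccccc1)C(=O)O | intermediate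
18 | mixed anhydride of 17 with trifluoroacetic acid, (2R,3R) | c1ccccc1COc1cc(OCc2ccccc2)cc(c1)O[C@H](c1ccc(O[Si](C(C)C)(C(C)C)C(C)C)c(O[Si](C(C)C)(C(C)C)C(C)C)c1)[C@@H](OCc1ccccc1)C(=O)OC(=O)C(F)(F)F | intermediate
19 | (2R,3R)-3,5,7-tris(benzyloxy)-2-[3,4-bis(triisopropylsilyloxy)phenyl]chroman-4-one | c1ccccc1COc1cc(OCc2ccccc2)c2c(c1)O[C@H](c1ccc(O[Si](C(C)C)(C(C)C)C(C)C)c(O[Si](C(C)C)(C(C)C)C(C)C)c1)[C@@H](OCc1ccccc1)C2=O | intermediate
20 | (2R,3R)-3,5,7-trihydroxy-2-[3,4-bis(triisopropylsilyloxy)phenyl]chroman-4-one | Oc1cc(O)c2c(c1)O[C@H](c1ccc(O[Si](C(C)C)(C(C)C)C(C)C)c(O[Si](C(C)C)(C(C)C)C(C)C)c1)[C@@H](O)C2=O | intermediate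
21 | 3-methylbut-2-en-1-ol | CC(C)=CCO | starting material
22 | (2R,3R)-3,5-dihydroxy-7-[(3-methylbut-2-en-1-yl)oxy]-2-[3,4-bis(triisopropylsilyloxy)phenyl]chroman-4-one | CC(C)=CCOc1cc(O)c2c(c1)O[C@H](c1ccc(O[Si](C(C)C)(C(C)C)C(C)C)c(O[Si](C(C)C)(C(C)C)C(C)C)c1)[C@@H](O)C2=O | intermediate
23 | (2R,3R)-2-(3,4-dihydroxyphenyl)-3,5-dihydroxy-7-[(3-methylbut-2-en-1-yl)oxy]chroman-4-one | CC(C)=CCOc1cc(O)c2c(c1)O[C@H](c1ccc(O)c(O)c1)[C@@H](O)C2=O | target

## Step count and risk

Total step count: 12. Longest linear sequence: 11 steps (steps 1 and 3 to 12, from 1); step 2 is the side branch that prepares 7.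

**Step 9 (key step).** The most likely failure is acid-promoted ionisation of the benzylic O1–C2 bond by the trifluoroacetic acid that the step liberates. The para siloxy group of ring B stabilises the cation, which would scramble C2 or detach ring A. A second risk is C-trifluoroacetylation of the very electron-rich ring A before it closes. The fallback replaces the acid-generating anhydride with a buffered amide activation. Acid 17 would be coupled with dimethylamine (EDC, HOBt, CH2Cl2) to the N,N-dimethylamide of 17, F1. Treatment with Tf2O and 2-fluoropyridine in CH2Cl2 at −78 → 0 °C would then effect a Vilsmeier–Haack-type intramolecular acylation to the cyclic 4-iminium triflate F2. This is not isolated; aqueous NaHCO3 hydrolyses it and the route is rejoined at 19. Any partial epimerisation at C3 on this path would be corrected by equilibration to the trans-diequatorial isomer.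

**Step 6.** The hindered, electron-rich benzylic carbinol may react partly through an ionised intermediate, eroding the inversion and giving some syn ether, or may eliminate or react sluggishly. The fallback forms the ether with retention after inverting the carbinol. Alcohol 12 would be oxidised with Dess–Martin periodinane to the (S)-alpha-benzyloxy aryl ketone F3. Chelation-controlled reduction with Zn(BH4)2 (Et2O, −20 °C; hydride delivered to the zinc chelate of the ketone and the alpha-benzyloxy oxygen) should give the anti alcohol F4. Ullmann-type O-arylation of F4 with 1,3-bis(benzyloxy)-5-iodobenzene F5 (CuI, 3,4,7,8-tetramethyl-1,10-phenanthroline, Cs2CO3, toluene, 80 °C) leaves the carbinol configuration untouched and returns to the route at 14.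

**Step 11.** The redox condensation may activate the free 3-OH instead of 21, leading to dehydration towards the flavonol or to O3 ethers, or may over-alkylate at O5. The fallback is an ionic alkylation: 20 would be treated with one equivalent of K2CO3 and 1-bromo-3-methylbut-2-ene F6 in acetone at rt. Only the most acidic 7-OH is deprotonated, and its phenoxide is alkylated at the primary carbon, rejoining the route at 22.

**Step 10.** Over-reduction of the C4 carbonyl or hydrogenolytic opening of the benzylic C2–O1 bond may compete, particularly because the aliphatic 3-O-benzyl ether is the slowest of the three to cleave. The fallback removes the benzyl groups by Lewis acid instead of hydrogen: 19 would be treated with BCl3 and pentamethylbenzene as cation scavenger in CH2Cl2 at −78 °C, giving 20 directly without any new intermediate.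

## Further compounds

F1 | step 9 | (2R,3R)-2-(benzyloxy)-3-[3,5-bis(benzyloxy)phenoxy]-3-[3,4-bis(triisopropylsilyloxy)phenyl]-N,N-dimethylpropanamide | c1ccccc1COc1cc(OCc2ccccc2)cc(c1)O[C@H](c1ccc(O[Si](C(C)C)(C(C)C)C(C)C)c(O[Si](C(C)C)(C(C)C)C(C)C)c1)[C@@H](OCc1ccccc1)C(=O)N(C)C
F2 | step 9 | N-[(2R,3S)-3,5,7-tris(benzyloxy)-2-[3,4-bis(triisopropylsilyloxy)phenyl]chroman-4-ylidene]-N-methylmethanaminium trifluoromethanesulfonate | c1ccccc1COc1cc(OCc2ccccc2)c2c(c1)O[C@H](c1ccc(O[Si](C(C)C)(C(C)C)C(C)C)c(O[Si](C(C)C)(C(C)C)C(C)C)c1)[C@@H](OCc1ccccc1)C2=[N+](C)C.[O-]S(=O)(=O)C(F)(F)F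
F3 | step 6 | (S)-2-(benzyloxy)-3-[(tert-butyldimethylsilyl)oxy]-1-[3,4-bis(triisopropylsilyloxy)phenyl]propan-1-one | O=C(c1ccc(O[Si](C(C)C)(C(C)C)C(C)C)c(O[Si](C(C)C)(C(C)C)C(C)C)c1)[C@@H](OCc1ccccc1)CO[Si](C)(C)C(C)(C)C
F4 | step 6 | (1R,2S)-2-(benzyloxy)-3-[(tert-butyldimethylsilyl)oxy]-1-[3,4-bis(triisopropylsilyloxy)phenyl]propan-1-ol | O[C@H](c1ccc(O[Si](C(C)C)(C(C)C)C(C)C)c(O[Si](C(C)C)(C(C)C)C(C)C)c1)[C@@H](OCc1ccccc1)CO[Si](C)(C)C(C)(C)C
F5 | step 6 | 1,3-bis(benzyloxy)-5-iodobenzene | Ic1cc(OCc2ccccc2)cc(OCc2ccccc2)c1
F6 | step 11 | 1-bromo-3-methylbut-2-ene | CC(C)=CCBr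
F0 | step 10 | none | none
A1 | alternative 1 | (2R,3R)-2-[3,4-bis(tert-butyldimethylsilyloxy)phenyl]-3-(tert-butyldimethylsilyloxy)-2,3-dihydro-4H-pyran-4-one | O1[C@H](c2ccc(O[Si](C)(C)C(C)(C)C)c(O[Si](C)(C)C(C)(C)C)c2)[C@@H](O[Si](C)(C)C(C)(C)C)C(=O)C=C1
A2 | alternative 1 | (1E,3Z)-1-methoxy-3,4-bis(tert-butyldimethylsilyloxy)buta-1,3-diene | CO/C=C/C(O[Si](C)(C)C(C)(C)C)=C/O[Si](C)(C)C(C)(C)C
A3 | alternative 1 | 3,4-bis(tert-butyldimethylsilyloxy)benzaldehyde | O=Cc1ccc(O[Si](C)(C)C(C)(C)C)c(O[Si](C)(C)C(C)(C)C)c1
A4 | alternative 2 | (2R,3R)-3,5-bis(methoxymethoxy)-2-[3,4-bis(methoxymethoxy)phenyl]-7-[(3-methylbut-2-en-1-yl)oxy]chroman-4-one | CC(C)=CCOc1cc(OCOC)c2c(c1)O[C@H](c1ccc(OCOC)c(OCOC)c1)[C@@H](OCOC)C2=O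
A5 | alternative 2 | 3-(methoxymethoxy)-5-[(3-methylbut-2-en-1-yl)oxy]-2-(trimethylsilyl)phenyl trifluoromethanesulfonate | CC(C)=CCOc1cc(OCOC)c([Si](C)(C)C)c(OS(=O)(=O)C(F)(F)F)c1
A6 | alternative 2 | methyl (2R,3R)-3-hydroxy-2-(methoxymethoxy)-3-[3,4-bis(methoxymethoxy)phenyl]propanoate | O[C@H](c1ccc(OCOC)c(OCOC)c1)[C@@H](OCOC)C(=O)OC
A7 | alternative 3 | (2R,3R)-5-hydroxy-3-(methoxymethoxy)-2-[3,4-bis(methoxymethoxy)phenyl]-7-(triisopropylsilyloxy)chroman-4-one | CC(C)[Si](C(C)C)(C(C)C)Oc1cc(O)c2c(c1)O[C@H](c1ccc(OCOC)c(OCOC)c1)[C@@H](OCOC)C2=O
A8 | alternative 3 | (2R,3R)-6-(2-diazoacetyl)-3-(methoxymethoxy)-2-[3,4-bis(methoxymethoxy)phenyl]-2,3-dihydro-4H-pyran-4-one | O1[C@H](c2ccc(OCOC)c(OCOC)c2)[C@@H](OCOC)C(=O)C=C1C(=O)C=[N+]=[N-]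
A9 | alternative 3 | (ethynyloxy)triisopropylsilane | C#CO[Si](C(C)C)(C(C)C)C(C)C
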